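A pitfall when you repeat this flask: two E go at each turn of the loss step, so you may expect a larger charge of E to give less than a doubled rate. Reckon it in logarithms, with fractions of the charge.

- south-east: X 0.20 M; E 0.0064 mol%; the very flask that is asked about, followed so far
- flask: X 0.20 M; E 0.0064 mol%

south-east run (percent of the X charged)

| time / min | J / % | X / % |
|---|---|---|
| 0.667 | 12.1 | 90.0 |
| 1.33 | 20.5 | 80.0 |
| 2.00 | 26.6 | 74.0 |
| 2.50 | 33.8 | 67.4 |

(readings scatter by 1 percentage point)

- what may be going on: X + E -> J + E; 2 E -> D
- no earlier run changes the charge of E; that part of a forecast is a guess

* apparent order in E when 20% of the X are converted (percent change of the rate of making J for one percent more E charged)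
* factor on the rate of making J when 20% of the X are converted if E is charged twice over

1. Take the logarithm of the fraction of X left, in which a pseudo-first-order curve is straight. The last reading gives 0.395 after 2.50 min, so the mean constant is 0.158 min⁻¹.

2. Reaching 20% conversion needs a logarithm of 0.223. Dividing by the constant gives the clock, the time from the start until 20% of the X is converted: 1.41 min.

3. Test the constant on an earlier reading: it puts X at 81.0% after 1.33 min, and the reading there is 80.0%.

4. The weak link is the charge, which no run changes, so this step rests on the proposed steps and not on a reading. Let e be the fraction of the charge still E. X falls at a rate proportional to the charge times e, and e falls at a rate proportional to the charge times e squared. Divide one by the other and the charge cancels, so at equal conversion e is the same.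

5. With E charged twice over, the clock shortens to 0.705 min and the rate at 20% conversion doubles. The logarithm of the rate then rises as that of the charge does, so you commit to order 1 and factor 2, with no loss constant needed.

The forecast gave order 1 and factor 2, saying “Doubling E makes everything happen twice as fast”.

The simulation gives order 1.0 and factor 2.00.

    X + E → J + E, rate k1*[X]*[E]/(1 + ([X]/Km1) + ([J]/Kp1)) (13.6 mM, 0.0665 M, k = 2.26 × 10⁵ M⁻¹ min⁻¹)
    2 E → D (k = 13300 M⁻¹ min⁻¹)

This flask passes 20% conversion at 1.36 min, against your clock of 1.41 min, with 68.3% of the charge still E and 31.7% as D. Watch two times: by the loss step alone E has a first half-life of 2.94 min, and in this flask half of the turnover up to 12.0 min is done by 3.09 min, so the two times are close. At 12.0 min this flask still holds 26.9% of its X, with E down to 19.7% of the charge.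

All runs come from a simulation on assumed constants; noise was put on by code.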